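The target is cut at the C7–C8 bond, between the benzylic carbinol carbon on guaiacyl ring A and the carbon bearing the ether oxygen of dimethoxyphenyl ring B. The key step exploits the syn (threo) C7 hydroxyl/C8 aryloxy pair: an auxiliary-controlled syn aldol addition of the Z-boron enolate of an (S)-4-benzyl-N-(aryloxyacetyl)oxazolidinone (ring B, C8, C9) to a vanillin-derived aldehyde (ring A, C7) forms the bond and sets 7R and 8R in one operation. All four primary alcohols are carried as carboxyl derivatives (imide at C9, methyl ester on ring B, malonate on the ring A ether), so a single hydride reduction after the aldol should deliver the target without protecting groups.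

Key step: step 4

Remark: C9 is the CH2OH carbon on C8, and (S)-4-benzyl-3-(chloroacetyl)oxazolidin-2-one is assumed to be a catalogue compound (otherwise one extra N-acylation of (S)-4-benzyloxazolidin-2-one with chloroacetyl chloride is needed).

Step 1
Reactants: 1 vanillin; 2 diethyl chloromalonate
Product: 3 diethyl 2-(4-formyl-2-methoxyphenoxy)propanedioate
Conditions: K2CO3, acetone, reflux
Reagents that add atoms: none
Why: Williamson ether synthesis, in which the weakly basic para-formyl phenoxide should displace chloride from the doubly activated malonate carbon (SN2); the chloro rather than the bromo malonate is chosen to suppress halophilic attack, the product has only one malonate hydrogen so no Knoevenagel condensation can go to completion, and no stereocentre is formed.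

Step 2
Reactants: 4 sinapic acid
Product: 6 methyl 3-(4-hydroxy-3,5-dimethoxyphenyl)propanoate, via dihydrosinapic acid 5 (not isolated)
Conditions: H2 (1 atm), 10% Pd/C, MeOH, rt; filter; then H2SO4 (cat.), reflux
Reagents that add atoms: methanol CO
Why: Heterogeneous catalytic hydrogenation of the cinnamic C=C bond (arene and phenol untouched at 1 atm) followed by Fischer esterification in the same methanol; no stereocentre is formed.

Step 3
Reactants: 6 methyl 3-(4-hydroxy-3,5-dimethoxyphenyl)propanoate; 7 (S)-4-benzyl-3-(chloroacetyl)oxazolidin-2-one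
Product: 8 (4S)-4-benzyl-3-{2-[2,6-dimethoxy-4-(3-methoxy-3-oxopropyl)phenoxy]acetyl}oxazolidin-2-one
Conditions: K2CO3, NaI (cat.), acetone, rt to 45 °C
Reagents that add atoms: none
Why: Williamson ether synthesis on an α-halo imide with Finkelstein activation by iodide, in which the hindered 2,6-dimethoxyphenoxide should prefer SN2 attack at the CH2 carbon over attack at the imide carbonyl; the auxiliary stereocentre is not involved.

Step 4
Reactants: 8 (4S)-4-benzyl-3-{2-[2,6-dimethoxy-4-(3-methoxy-3-oxopropyl)phenoxy]acetyl}oxazolidin-2-one; 3 diethyl 2-(4-formyl-2-methoxyphenoxy)propanedioate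
Product: 10 diethyl 2-{4-[(1R,2S)-3-[(4S)-4-benzyl-2-oxooxazolidin-3-yl]-2-[2,6-dimethoxy-4-(3-methoxy-3-oxopropyl)phenoxy]-1-hydroxy-3-oxopropyl]-2-methoxyphenoxy}propanedioate (syn aldol adduct), via Z-dibutylboron enolate 9 (not isolated)
Conditions: Bu2BOTf (1.1 equiv), iPr2NEt (1.3 equiv), CH2Cl2, −78 → 0 °C; then 3, −78 → 0 °C; then pH 7 phosphate buffer, MeOH, 30% H2O2, 0 °C
Reagents that add atoms: dibutylboron triflate CCCCB(CCCC)OS(=O)(=O)C(F)(F)F (supplies the Bu2B group of intermediate 9 only; no atom of it stays in product 10)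
Why: Bu2BOTf and iPr2NEt soft-enolize only the imide CH2 (the methyl ester is not acidic enough, and aldehyde 3 with its malonate is added only after enolization is complete) to give Z-enolate 9, with the aryloxy oxygen cis to the O–B oxygen to avoid allylic 1,3-strain with the auxiliary. The aldehyde then binds to boron and the C7–C8 bond forms through a closed chair Zimmerman–Traxler transition state; the closest known reaction type is the Evans syn aldol of N-glycolyl and N-(aryloxyacetyl) oxazolidinones, which is established for arylglycerol β-aryl ether units. No ring is closed. C8 is controlled by the auxiliary: with the oxazolidinone carbonyl turned away from the enolate oxygen (dipole minimization) the (4S)-benzyl group covers one enolate face, so the aldehyde adds to the other and C8 becomes R in target numbering (2S in the acyl imide). C7 is controlled by the chair: the ring A aryl group sits equatorial, the enolate attacks the Si face of the aldehyde and the 7R syn (threo) carbinol should result. The step needs chemoselectivity (one enolizable partner, one electrophile) and syn selectivity; the first is secured by the non-enolizable aldehyde and the inertness of esters toward boron enolates at low temperature, the second by the fixed Z geometry and the tight boron-centred transition state.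

Step 5
Reactants: 10 syn aldol adduct
Product: 11 (1R,2R)-1-{4-[(1,3-dihydroxypropan-2-yl)oxy]-3-methoxyphenyl}-2-[4-(3-hydroxypropyl)-2,6-dimethoxyphenoxy]propane-1,3-diol (target)
Conditions: LiBH4 (excess), THF–MeOH, 0 °C → rt; then aq. NH4Cl
Reagents that add atoms: none
Why: Reductive cleavage of the N-acyl oxazolidinone and ester-to-alcohol reduction of the methyl ester and both malonate esters by LiBH4/MeOH (hydride reduction) should unveil C9–OH, the propanol terminus and the 1,3-diol together; the imide is reduced first and fast so retro-aldol is not expected, the transient α-aryloxy aldehyde is reduced faster than it enolizes, and C7 and C8 are therefore not touched.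

Compound list
1 | vanillin (4-hydroxy-3-methoxybenzaldehyde) | COc1cc(C=O)ccc1O | starting material
2 | diethyl chloromalonate (diethyl 2-chloropropanedioate) | CCOC(=O)C(Cl)C(=O)OCC | starting material
3 | diethyl 2-(4-formyl-2-methoxyphenoxy)propanedioate | CCOC(=O)C(Oc1ccc(C=O)cc1OC)C(=O)OCC | intermediate
4 | sinapic acid ((E)-3-(4-hydroxy-3,5-dimethoxyphenyl)prop-2-enoic acid) | COc1cc(/C=C/C(=O)O)cc(OC)c1O | starting material
5 | dihydrosinapic acid (3-(4-hydroxy-3,5-dimethoxyphenyl)propanoic acid) | COc1cc(CCC(=O)O)cc(OC)c1O | intermediate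
6 | methyl 3-(4-hydroxy-3,5-dimethoxyphenyl)propanoate | COC(=O)CCc1cc(OC)c(O)c(OC)c1 | intermediate
7 | (S)-4-benzyl-3-(chloroacetyl)oxazolidin-2-one | O=C1OC[C@H](Cc2ccccc2)N1C(=O)CCl | starting material
8 | (4S)-4-benzyl-3-{2-[2,6-dimethoxy-4-(3-methoxy-3-oxopropyl)phenoxy]acetyl}oxazolidin-2-one | COC(=O)CCc1cc(OC)c(OCC(=O)N2[C@@H](Cc3ccccc3)COC2=O)c(OC)c1 | intermediate
9 | Z-dibutylboron enolate of imide 8 (aryloxy oxygen cis to O–B) | COC(=O)CCc1cc(OC)c(O/C=C(\OB(CCCC)CCCC)N2[C@@H](Cc3ccccc3)COC2=O)c(OC)c1 | intermediate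
10 | diethyl 2-{4-[(1R,2S)-3-[(4S)-4-benzyl-2-oxooxazolidin-3-yl]-2-[2,6-dimethoxy-4-(3-methoxy-3-oxopropyl)phenoxy]-1-hydroxy-3-oxopropyl]-2-methoxyphenoxy}propanedioate | COc1cc([C@@H](O)[C@@H](C(=O)N2[C@@H](Cc3ccccc3)COC2=O)Oc4c(OC)cc(CCC(=O)OC)cc4OC)ccc1OC(C(=O)OCC)C(=O)OCC | intermediate
11 | (1R,2R)-1-{4-[(1,3-dihydroxypropan-2-yl)oxy]-3-methoxyphenyl}-2-[4-(3-hydroxypropyl)-2,6-dimethoxyphenoxy]propane-1,3-diol, the (7R,8R)-threo compound | COc1cc([C@@H](O)[C@@H](CO)Oc2c(OC)cc(CCCO)cc2OC)ccc1OC(CO)CO | target

Total step count: 5. Longest linear sequence: 4 steps (steps 2, 3, 4, 5); step 1 is the convergent branch.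

Steps most likely to fail

Step 4 (key step). The process at risk is competing soft enolization of the acidic malonate C–H of the aldehyde partner, and chelation of boron by its 1,3-diester. Either would consume reagent and aldehyde and lower conversion and syn selectivity. The fallback masks the ring A diol as silyl ethers instead of a malonate. It sets out from vanillin 1 and comes back to the route at target 11. Mitsunobu etherification of 1 with commercial 1,3-bis(tert-butyldimethylsilyloxy)propan-2-ol (PPh3, DIAD, THF, 0 °C → rt) should give 4-{[1,3-bis(tert-butyldimethylsilyloxy)propan-2-yl]oxy}-3-methoxybenzaldehyde F1, an aldehyde without an acidic C–H. Addition of the same boron enolate 9 to F1 under the conditions of step 4 should give the syn aldol adduct (4S)-4-benzyl-3-[(2S,3R)-3-(4-{[1,3-bis(tert-butyldimethylsilyloxy)propan-2-yl]oxy}-3-methoxyphenyl)-2-[2,6-dimethoxy-4-(3-methoxy-3-oxopropyl)phenoxy]-3-hydroxypropanoyl]oxazolidin-2-one F2. LiBH4 in THF–MeOH then has to reduce only the imide and the methyl ester and should give the bis-silylated triol (1R,2R)-1-(4-{[1,3-bis(tert-butyldimethylsilyloxy)propan-2-yl]oxy}-3-methoxyphenyl)-2-[4-(3-hydroxypropyl)-2,6-dimethoxyphenoxy]propane-1,3-diol F3. TBAF in THF removes both silyl groups and gives 11.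

Step 5. The process at risk is stalling of the mild hydride at the aryloxymalonate through deprotonation to an unreactive enolate. Forcing conditions on the free β-hydroxy imide would then invite retro-aldol cleavage or β-elimination. The fallback separates protection from reduction. It sets out from 10 and comes back at 11. Silylation of the C7 hydroxyl (TBSOTf, 2,6-lutidine, CH2Cl2, −78 °C) should give the silyl ether diethyl 2-{4-[(1R,2S)-3-[(4S)-4-benzyl-2-oxooxazolidin-3-yl]-1-(tert-butyldimethylsilyloxy)-2-[2,6-dimethoxy-4-(3-methoxy-3-oxopropyl)phenoxy]-3-oxopropyl]-2-methoxyphenoxy}propanedioate F4, which can no longer undergo retro-aldol. Exhaustive reduction with the stronger LiAlH4 (THF, 0 °C), the classical reagent for aryloxymalonates, should give the monosilylated tetraol 2-{4-[(1R,2R)-1-(tert-butyldimethylsilyloxy)-3-hydroxy-2-[4-(3-hydroxypropyl)-2,6-dimethoxyphenoxy]propyl]-2-methoxyphenoxy}propane-1,3-diol F5. Any silyl migration to O9 is harmless, because TBAF in THF then gives 11.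

Step 3. The process at risk is acyl transfer from the imide to the phenoxide, or carbonate-induced opening of the oxazolidinone, in competition with the SN2 displacement. The fallback builds the aryloxyacetic acid first and attaches the auxiliary last. It sets out from 6 and comes back at 8. Alkylation of 6 with tert-butyl bromoacetate (K2CO3, acetone, reflux) should give tert-butyl 2-[2,6-dimethoxy-4-(3-methoxy-3-oxopropyl)phenoxy]acetate F6. Trifluoroacetic acid in CH2Cl2 cleaves only the tert-butyl ester and should give 2-[2,6-dimethoxy-4-(3-methoxy-3-oxopropyl)phenoxy]acetic acid F7. Pivaloyl chloride and Et3N (THF, −20 °C) convert it into the mixed pivalic anhydride F8, which is not isolated. This acylates commercial (S)-4-benzyloxazolidin-2-one in the presence of LiCl and Et3N to give 8.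

Further compounds
F1 | step 4 | 4-{[1,3-bis(tert-butyldimethylsilyloxy)propan-2-yl]oxy}-3-methoxybenzaldehyde | COc1cc(C=O)ccc1OC(CO[Si](C)(C)C(C)(C)C)CO[Si](C)(C)C(C)(C)C
F2 | step 4 | (4S)-4-benzyl-3-[(2S,3R)-3-(4-{[1,3-bis(tert-butyldimethylsilyloxy)propan-2-yl]oxy}-3-methoxyphenyl)-2-[2,6-dimethoxy-4-(3-methoxy-3-oxopropyl)phenoxy]-3-hydroxypropanoyl]oxazolidin-2-one | COc1cc([C@@H](O)[C@@H](C(=O)N2[C@@H](Cc3ccccc3)COC2=O)Oc4c(OC)cc(CCC(=O)OC)cc4OC)ccc1OC(CO[Si](C)(C)C(C)(C)C)CO[Si](C)(C)C(C)(C)C
F3 | step 4 | (1R,2R)-1-(4-{[1,3-bis(tert-butyldimethylsilyloxy)propan-2-yl]oxy}-3-methoxyphenyl)-2-[4-(3-hydroxypropyl)-2,6-dimethoxyphenoxy]propane-1,3-diol | COc1cc([C@@H](O)[C@@H](CO)Oc2c(OC)cc(CCCO)cc2OC)ccc1OC(CO[Si](C)(C)C(C)(C)C)CO[Si](C)(C)C(C)(C)C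
F4 | step 5 | diethyl 2-{4-[(1R,2S)-3-[(4S)-4-benzyl-2-oxooxazolidin-3-yl]-1-(tert-butyldimethylsilyloxy)-2-[2,6-dimethoxy-4-(3-methoxy-3-oxopropyl)phenoxy]-3-oxopropyl]-2-methoxyphenoxy}propanedioate | COc1cc([C@@H](O[Si](C)(C)C(C)(C)C)[C@@H](C(=O)N2[C@@H](Cc3ccccc3)COC2=O)Oc4c(OC)cc(CCC(=O)OC)cc4OC)ccc1OC(C(=O)OCC)C(=O)OCC
F5 | step 5 | 2-{4-[(1R,2R)-1-(tert-butyldimethylsilyloxy)-3-hydroxy-2-[4-(3-hydroxypropyl)-2,6-dimethoxyphenoxy]propyl]-2-methoxyphenoxy}propane-1,3-diol | COc1cc([C@@H](O[Si](C)(C)C(C)(C)C)[C@@H](CO)Oc2c(OC)cc(CCCO)cc2OC)ccc1OC(CO)CO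
F6 | step 3 | tert-butyl 2-[2,6-dimethoxy-4-(3-methoxy-3-oxopropyl)phenoxy]acetate | COC(=O)CCc1cc(OC)c(OCC(=O)OC(C)(C)C)c(OC)c1
F7 | step 3 | 2-[2,6-dimethoxy-4-(3-methoxy-3-oxopropyl)phenoxy]acetic acid | COC(=O)CCc1cc(OC)c(OCC(=O)O)c(OC)c1
F8 | step 3 | 2-[2,6-dimethoxy-4-(3-methoxy-3-oxopropyl)phenoxy]acetic pivalic anhydride | COC(=O)CCc1cc(OC)c(OCC(=O)OC(=O)C(C)(C)C)c(OC)c1
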